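Ring B of this eudesmane (eudesmane numbering) is cut at C5–C6 and C9–C10. Its C8 ketone lies 1,4 to the ring-fusion methine C5, the pattern left by a 2-silyloxydiene, while the angular methyl carbon C10 and the carbinol carbon C4 map onto the β-carbon and carbonyl of 3-methylcyclohex-2-enone. A catalyst-controlled enantioselective Diels–Alder reaction of these two achiral partners therefore closes ring B, forges both bonds and sets the quaternary C10 stereocentre in one operation. It delivers C4 as a ketone and C8 as a regiodefined silyl enol ether, from which the C15 methyl, the 3,4-cis-diol, the C11 carbinol and the C6–C7 alkene are elaborated.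

Key step: step 2

Numbering: the discussion uses eudesmane numbering (ring A = C1–C5 and C10; ring B = C5–C10; C11 = side-chain carbinol carbon; C14 = angular methyl; C15 = methyl on C4). Compound names use naphthalene numbering.

Assumption: the sense of induction in step 2 is taken from the α-C–H···O binding model of oxazaborolidinium catalysts, which predicts that the (S)-catalyst exposes the C3-Si face of the enone; should the sense prove opposite, the equally available (R)-catalyst is used.

Step 1
Reactants: 1 methyl vinyl ketone (but-3-en-2-one)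
Product: 2 2-(tert-butyldimethylsilyloxy)buta-1,3-diene
Conditions: TBSOTf, Et3N, Et2O, 0 °C; non-aqueous work-up, distillation
Reagents that add atoms: tert-butyldimethylsilyl trifluoromethanesulfonate, CC(C)(C)[Si](C)(C)OS(=O)(=O)C(F)(F)F
Why: Soft enolisation and O-silylation of the methyl ketone (silyl dienol ether formation) should give the cross-conjugated 2-silyloxydiene; no stereocentre is formed.

Step 2
Reactants: 3 3-methylcyclohex-2-en-1-one; 2 2-(tert-butyldimethylsilyloxy)buta-1,3-diene
Product: 4 (4aR,8aS)-6-[(tert-butyldimethylsilyl)oxy]-4a-methyl-3,4,4a,5,8,8a-hexahydronaphthalen-1(2H)-one (cis-fused adduct)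
Conditions: (S)-3,3-diphenyl-1-(o-tolyl)tetrahydropyrrolo[1,2-c][1,3,2]oxazaborole (20 mol %), AlBr3 (16 mol %), diene in twofold excess, CH2Cl2, −40 to −10 °C; Et3N quench
Reagents that add atoms: none
Why: Proposed new method: the AlBr3-activated oxazaborolidine binds the enone carbonyl syn to C2–H, so that the diene CH2 terminus next to the siloxy carbon attacks the β-carbon (Mukaiyama–Michael-like first bond, creating the quaternary centre) and the resulting enolate/siloxyallyl cation pair collapses at the other diene terminus, which amounts to a strongly asynchronous [4+2] cycloaddition. The closest known reactions are the oxazaborolidinium-catalysed enantioselective Diels–Alder reactions of cyclohex-2-enone and quinones with 2-silyloxybutadienes and the racemic AlBr3/AlMe3-promoted cycloaddition of 3-methylcyclohex-2-enone with 2-silyloxydienes; their combination on a β,β-disubstituted enone is the untested part. Ring B is closed by intermolecular suprafacial [4+2] addition, giving a six-membered, cis-fused ring. C4a (R, the angular methyl carbon) is set by catalyst control, the catalyst phenyl group shielding the C3-Re face so that the diene adds to the C3-Si face; C8a follows from suprafacial addition (cis, S) and is corrected in step 3. Regioselectivity is secured by matching the largest HOMO coefficient (diene CH2 adjacent to the siloxy carbon) with the largest LUMO coefficient (enone β-carbon), which places the siloxy carbon 1,4 to the ring-fusion CH; excess diene and strictly aprotic conditions guard against protodesilylation.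

Step 3
Reactants: 4 cis-fused adduct
Product: 5 (4aR,8aR)-6-[(tert-butyldimethylsilyl)oxy]-4a-methyl-3,4,4a,5,8,8a-hexahydronaphthalen-1(2H)-one (trans-fused ketone)
Conditions: KOt-Bu (0.2 equiv), t-BuOH/THF, 0 °C to rt; chromatography, residual cis isomer recycled
Reagents that add atoms: none
Why: Enolate-mediated epimerisation under thermodynamic control should favour the trans-fused decalone and sets C8a (R); the hindered alkoxide in catalytic amount should spare the silyl enol ether.

Step 4
Reactants: 5 trans-fused ketone
Product: 7 (4aR,8aR)-6-[(tert-butyldimethylsilyl)oxy]-4a-methyl-3,4,4a,5,8,8a-hexahydronaphthalen-1-yl trifluoromethanesulfonate, via lithium enolate 6 (not isolated)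
Conditions: LiN(i-Pr)2 (1.1 equiv), THF, −78 °C; then PhNTf2, −78 to 0 °C
Reagents that add atoms: N-phenylbis(trifluoromethanesulfonimide), O=S(=O)(N(c1ccccc1)S(=O)(=O)C(F)(F)F)C(F)(F)F
Why: Kinetic deprotonation at the less hindered C2 methylene rather than the ring-fusion methine, followed by O-triflation (enol triflate formation), should fix the ring A double bond at eudesmane C3–C4 without disturbing C8a.

Step 5
Reactants: 7 enol triflate
Product: 8 tert-butyl{[(4aR,8aR)-5,8a-dimethyl-1,4,4a,7,8,8a-hexahydronaphthalen-2-yl]oxy}dimethylsilane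
Conditions: MeMgBr (1.5 equiv), Fe(acac)3 (5 mol %), THF/NMP, −30 to 0 °C; pH 7 buffer work-up
Reagents that add atoms: methylmagnesium bromide, C[Mg]Br
Why: Iron-catalysed cross-coupling of the alkenyl triflate with the Grignard reagent should install the C15 methyl with retention of the alkene position; the silyl enol ether is inert at this temperature and no stereocentre is touched.

Step 6
Reactants: 8 silyl enol ether
Product: 9 (4aR,8aR)-3-(2-hydroxypropan-2-yl)-5,8a-dimethyl-3,4,4a,7,8,8a-hexahydronaphthalen-2(1H)-one (mixture of C3 epimers)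
Conditions: acetone (5 equiv), TiCl4 (1.1 equiv), 2,6-di-tert-butyl-4-methylpyridine, CH2Cl2, −78 °C; aq. NaHCO3 quench at −78 °C
Reagents that add atoms: acetone, CC(C)=O
Why: Mukaiyama aldol addition: the enol ether carbon C3 (eudesmane C7) attacks TiCl4-activated acetone regiospecifically; the new C3 stereocentre is inconsequential because it becomes sp2 in step 7.

Step 7
Reactants: 9 ketol
Product: 10 (4aR,8aR)-3-(2-hydroxypropan-2-yl)-5,8a-dimethyl-4a,7,8,8a-tetrahydronaphthalen-2(1H)-one
Conditions: IBX (2.5 equiv), DMSO, 65 °C
Reagents that add atoms: none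
Why: IBX-mediated α,β-dehydrogenation of the ketone can only occur toward C3–C4 because the other α-carbon (C1) is flanked by the quaternary C8a, which has no hydrogen; the tertiary alcohol is not oxidised.

Step 8
Reactants: 10 dienone alcohol
Product: 11 (4aR,5S,6R,8aR)-5,6-dihydroxy-3-(2-hydroxypropan-2-yl)-5,8a-dimethyl-4a,5,6,7,8,8a-hexahydronaphthalen-2(1H)-one
Conditions: OsO4 (5 mol %), NMO (1.3 equiv), acetone/H2O, 0 °C to rt; aq. Na2SO3
Reagents that add atoms: osmium tetroxide, O=[Os](=O)(=O)=O; N-methylmorpholine N-oxide, C[N+]1([O-])CCOCC1; water, O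
Why: Upjohn dihydroxylation should take place at the electron-rich trisubstituted ring A alkene rather than the enone, by syn addition from the α-face anti to the axial angular methyl, setting C5 (S) and C6 (R) as the cis-diol.

Step 9
Reactants: 11 triol
Product: 12 (1S,2R,4aR,8aR)-1-hydroxy-7-(2-hydroxypropan-2-yl)-1,4a-dimethyl-6-oxo-1,2,3,4,4a,5,6,8a-octahydronaphthalen-2-yl 3-methylbut-2-enoate (target; 3α-senecioyloxy-4α,11-dihydroxyeudesm-6-en-8-one)
Conditions: 3-methylbut-2-enoyl chloride (1.5 equiv), pyridine, DMAP (10 mol %), CH2Cl2, 0 °C to rt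
Reagents that add atoms: 3-methylbut-2-enoyl chloride, CC(C)=CC(=O)Cl
Why: DMAP-catalysed acylation should be selective for the only secondary hydroxyl, the two tertiary hydroxyls being unreactive; pyridine as the sole base limits deconjugation of the senecioyl unit and no stereocentre is affected.

Compound list
1 | methyl vinyl ketone (but-3-en-2-one) | CC(=O)C=C | starting material
2 | 2-(tert-butyldimethylsilyloxy)buta-1,3-diene | C=CC(=C)O[Si](C)(C)C(C)(C)C | intermediate
3 | 3-methylcyclohex-2-en-1-one | CC1=CC(=O)CCC1 | starting material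
4 | (4aR,8aS)-6-[(tert-butyldimethylsilyl)oxy]-4a-methyl-3,4,4a,5,8,8a-hexahydronaphthalen-1(2H)-one (cis-fused) | O=C1CCC[C@]2(C)CC(O[Si](C)(C)C(C)(C)C)=CC[C@H]12 | intermediate
5 | (4aR,8aR)-6-[(tert-butyldimethylsilyl)oxy]-4a-methyl-3,4,4a,5,8,8a-hexahydronaphthalen-1(2H)-one (trans-fused) | O=C1CCC[C@]2(C)CC(O[Si](C)(C)C(C)(C)C)=CC[C@@H]12 | intermediate
6 | lithium (4aR,8aR)-6-[(tert-butyldimethylsilyl)oxy]-4a-methyl-3,4,4a,5,8,8a-hexahydronaphthalen-1-olate | [Li+].[O-]C1=CCC[C@]2(C)CC(O[Si](C)(C)C(C)(C)C)=CC[C@@H]12 | intermediate
7 | (4aR,8aR)-6-[(tert-butyldimethylsilyl)oxy]-4a-methyl-3,4,4a,5,8,8a-hexahydronaphthalen-1-yl trifluoromethanesulfonate | FC(F)(F)S(=O)(=O)OC1=CCC[C@]2(C)CC(O[Si](C)(C)C(C)(C)C)=CC[C@@H]12 | intermediate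
8 | tert-butyl{[(4aR,8aR)-5,8a-dimethyl-1,4,4a,7,8,8a-hexahydronaphthalen-2-yl]oxy}dimethylsilane | CC1=CCC[C@]2(C)CC(O[Si](C)(C)C(C)(C)C)=CC[C@@H]12 | intermediate
9 | (4aR,8aR)-3-(2-hydroxypropan-2-yl)-5,8a-dimethyl-3,4,4a,7,8,8a-hexahydronaphthalen-2(1H)-one (C3 epimer mixture) | CC1=CCC[C@]2(C)CC(=O)C(C(C)(C)O)C[C@@H]12 | intermediate
10 | (4aR,8aR)-3-(2-hydroxypropan-2-yl)-5,8a-dimethyl-4a,7,8,8a-tetrahydronaphthalen-2(1H)-one | CC1=CCC[C@]2(C)CC(=O)C(C(C)(C)O)=C[C@@H]12 | intermediate
11 | (4aR,5S,6R,8aR)-5,6-dihydroxy-3-(2-hydroxypropan-2-yl)-5,8a-dimethyl-4a,5,6,7,8,8a-hexahydronaphthalen-2(1H)-one | O[C@@H]1CC[C@]2(C)CC(=O)C(C(C)(C)O)=C[C@H]2[C@]1(C)O | intermediate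
12 | (1S,2R,4aR,8aR)-1-hydroxy-7-(2-hydroxypropan-2-yl)-1,4a-dimethyl-6-oxo-1,2,3,4,4a,5,6,8a-octahydronaphthalen-2-yl 3-methylbut-2-enoate | CC(C)=CC(=O)O[C@@H]1CC[C@]2(C)CC(=O)C(C(C)(C)O)=C[C@H]2[C@]1(C)O | target

Total step count: 9
Longest linear sequence: 9 steps (1 to 12); 8 steps from 3.

Steps most likely to fail

Step 2 (the step labelled "Proposed new method:"). The chiral Lewis acid may fail to turn over with the β,β-disubstituted enone or may discriminate the enone faces poorly, and the diene may be consumed by protodesilylation or oligomerisation. Fallback: starting from 2 and 3, the known achiral cycloaddition promoted by AlBr3 with a minor portion of AlMe3 in toluene/CH2Cl2 at about −5 °C would give the racemic cis adduct, that is 4 together with its enantiomer, the (4aS,8aR) cis adduct F1. Equilibration under the step 3 conditions would give racemic trans ketone, that is 5 together with its enantiomer, the (4aS,8aS) trans ketone F2. Preparative chiral-phase SFC would then separate 5 from F2, and the route is rejoined at 5.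

Step 3. The cis/trans equilibrium of the angularly methylated decalone may lie too close to parity, and the alkoxide may slowly cleave or scramble the silyl enol ether. Fallback under kinetic control: starting from 4, LiN(SiMe3)2 (0.95 equiv) in THF at 0 °C to rt, with the residual ketone acting as proton shuttle, would equilibrate to the more substituted lithium enolate, the tetrasubstituted ring-fusion enolate F3. Inverse quench at −78 °C into 2,6-di-tert-butylphenol should protonate the ring-fusion carbon axially, on the face anti to the angular methyl, and so give the trans ketone directly; the route is rejoined at 5.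

Step 7. Dehydration or retro-aldol cleavage of the tertiary β-hydroxy ketone may compete at 65 °C, enolisation toward the hindered α-carbon may be slow, and the ring A alkene of the product may drift into conjugation through the doubly allylic ring-fusion hydrogen. Fallback by selenoxide elimination, which replaces steps 6 and 7: starting from 8, PhSeCl in CH2Cl2 at −78 °C would give the α-phenylselanyl ketone F4. Deprotonation at the selenium-bearing carbon with LiN(i-Pr)2 (THF, −78 °C) and addition of acetone would give the selanyl aldol F5. Oxidation with mCPBA (1.0 equiv, −78 °C) and warming with i-Pr2NH would trigger syn-elimination of the selenoxide toward the only β-hydrogens (on the ring CH2), and the route is rejoined at 10.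

Further compounds
F1 | step 2 | (4aS,8aR)-6-[(tert-butyldimethylsilyl)oxy]-4a-methyl-3,4,4a,5,8,8a-hexahydronaphthalen-1(2H)-one (enantiomer of 4) | O=C1CCC[C@@]2(C)CC(O[Si](C)(C)C(C)(C)C)=CC[C@@H]12
F2 | step 2 | (4aS,8aS)-6-[(tert-butyldimethylsilyl)oxy]-4a-methyl-3,4,4a,5,8,8a-hexahydronaphthalen-1(2H)-one (enantiomer of 5) | O=C1CCC[C@@]2(C)CC(O[Si](C)(C)C(C)(C)C)=CC[C@H]12
F3 | step 3 | lithium (4aR)-6-[(tert-butyldimethylsilyl)oxy]-4a-methyl-2,3,4,4a,5,8-hexahydronaphthalen-1-olate | [Li+].[O-]C1=C2CC=C(O[Si](C)(C)C(C)(C)C)C[C@@]2(C)CCC1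
F4 | step 7 | (4aR,8aR)-5,8a-dimethyl-3-(phenylselanyl)-3,4,4a,7,8,8a-hexahydronaphthalen-2(1H)-one (C3 undefined) | CC1=CCC[C@]2(C)CC(=O)C([Se]c3ccccc3)C[C@@H]12
F5 | step 7 | (4aR,8aR)-3-(2-hydroxypropan-2-yl)-5,8a-dimethyl-3-(phenylselanyl)-3,4,4a,7,8,8a-hexahydronaphthalen-2(1H)-one (C3 undefined) | CC1=CCC[C@]2(C)CC(=O)C([Se]c3ccccc3)(C(C)(C)O)C[C@@H]12
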